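## The problem

(R)-Sargachromenol 21 is a 2H-chromene: a benzene ring fused through C4a and C8a to a pyran that holds the C3=C4 double bond, with a hydroxyl on C6, a methyl on C8 and, on the quaternary carbon C2, a methyl group and a sixteen-carbon chain (C9' on C2 out to the carboxyl carbon C1'). C2 is the only stereocentre. Nothing in the molecule can control it, so its R configuration must be imported or set by a catalyst and then kept. Keeping it is a real constraint: C2-O1 is a tertiary allylic ether bond that ionises with acid, and a 2H-chromene opens reversibly to an ortho-quinone methide on irradiation or strong heating; either event racemises C2. The chain carries three trisubstituted olefins: C6'=C7' must be E, the carboxyl-bearing C2'=C3' must be Z (carboxyl cis to the chain, the less stable arrangement, which drifts to E under base or heat), and the isopropylidene end must survive. The 6-hydroxychromene is an electron-rich para-alkoxyphenol that air oxidises towards the quinone, fastest as its phenoxide. Two features open the route. O1 on C8a and the methyl on C8 are ortho neighbours, and the other neighbour of C8a, C4a, carries the C4=C3 arm, so adding an oxygen nucleophile and a carbon electrophile across a C8-C8a aryne gives exactly this pattern. And C2 with its methyl, C3 and the 4-methylpent-3-enyl arm is the skeleton and the stereocentre of (R)-linalool 3.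

## Retrosynthesis

Ring atoms are O1, C2, C3, C4, C4a, C5 to C8, C8a; chain atoms are C1' (carboxyl) to C9' (bonded to C2).

**21 to 19 (no skeletal bond).** The acid is traced to its methyl ester 20 and the phenol to its triisopropylsilyl ether 19. A free chromenol would not survive the oxidations and strong bases of the chain work, and a methyl ether would need Lewis acids for removal that ionise C2-O1. The silyl ether comes off with buffered fluoride and also serves the key step. The forward steps must spare the 2'Z olefin and keep air away from the phenoxide.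

**19 to 15 and 18 (C2'=C3').** This is the one olefin of the chain that no cheap terpene supplies, and it has the less stable geometry. A Still-Gennari olefination builds exactly that arrangement. Cutting at C6'=C7' instead would need an E-selective olefination of a methyl ketone and would discard an olefin that linalool provides. The C27 skeleton falls into the C19 aldehyde 15 and the C8 phosphonate 18, which is one alkylation away from commercial 16 and 17. The forward reaction must stay Z-selective with an alpha-branched phosphonate.

**15 to 10 (C4'-C5', then C5'-O).** Aldehyde 15 comes from nitrile 13, made from allylic bromide 12 and acetonitrile, which brings two carbons at an oxidation level one reduction away from the aldehyde. Bromide 12 comes from alcohol 11, and 11 from chromene 10 by allylic oxidation of the E methyl of the isopropylidene end. The C6'=C7' olefin and its E geometry are thus inherited, not built. Cleaving that olefin and rebuilding it by Wittig chemistry would cost more steps and would have to tell two olefins apart by electrophilic attack. The ene mechanism of SeO2 tells them apart by allylic hydrogens, which the chromene olefin lacks because C2 is quaternary. Precursor 10 carries the untouched linalool side chain.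

**10 to 5 and 6 (C8a-O1 and C8-CH3, the key cut).** Three neighbouring cuts are worse:
- Cutting O1-C2 (a phenol adding to a tertiary allylic cation, or oxa-6π closure of an ortho-quinone methide) makes C2 planar and loses the configuration.
- Cutting C8a-O1 alone by metal-catalysed etherification needs a halide on C8a flanked by the C8 methyl and the side arm, a 1,2,3,5-tetrasubstituted arene that has to be made, and tertiary alkoxides couple poorly.
- Direct substitution of fluoride is impossible on this electron-rich ring.

The aryne makes the unactivated fluoride reactive, and the need to functionalise C8 becomes the installation of the methyl group from iodomethane 6. The arene simplifies to a commercial 1,2,4-substitution pattern and the pyran to the open-chain carbinol 5. Since C2-O1 is never broken, the configuration of 3 is carried through. The forward reaction asks for lithiation at C8 only, in-plane closure by the alkoxide, and capture of the C8 aryllithium before it finds a proton. It also requires the Z olefin, because only then can oxygen reach C8a.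

**5 to 2 and 3 (C4-C4a, after a Z to E change).** The Z styrene 5 is traced to its E isomer 4, and 4 to aryl bromide 2 and linalool 3 by a Heck reaction. The Heck reaction takes 3 as sold, unprotected, and can only give the styrene because the carbinol carbon has no hydrogen. A Wittig route to the Z olefin would mean excising the vinyl group of 3 in the presence of its more reactive trisubstituted olefin. Semi-hydrogenation of an alkyne would need the enantiopure alkynol, which the chiral pool does not offer. The price is an uphill E to Z isomerisation, done with visible light before any photolabile chromene exists.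

**2 to 1 (O-Si).** Silylation of commercial 3-bromo-4-fluorophenol 1. The bulky silyl group is chosen over smaller ethers so that the ring positions beside its oxygen are shielded from lithiation.

## Roads not taken

**Alternative 1: oxygen-tethered Dötz benzannulation.**
- Cut: C8a-C4a, C5-C6 and C6-C7, so the benzene ring is assembled and not bought.
- Forward: the zerovalent chromium carbene A2, (CO)5Cr=C(OR)C(CH3)=CH2 with OR the tertiary alkoxide of a linalool-derived (Z)-enynol, is warmed. The tethered alkyne inserts, CO inserts, the dienylketene electrocyclises, and tautomerisation gives chromenol A1 with both rings closed.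
- Merits: two rings and three bonds in one step; the C6 hydroxyl arrives free from CO; the tether fixes the substitution pattern, so no question of lithiation site arises; C2 again comes from linalool.
- Weak points: A2 places a tertiary, allylic alkoxy group on an electron-poor carbene carbon. Such alkoxycarbenes are hard to make by alkoxide exchange, and their C-O bond behaves like that of an ester of a tertiary allylic alcohol, so it is prone to ionise, which would racemise C2. The (Z)-enyne still needs a cis olefin built from linalool, so the geometry problem of the chosen plan is not avoided. Chromium is stoichiometric. A1 emerges unprotected and must be silylated before the same chain extension.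
- Comparison: as a ring construction this road is more convergent than the chosen one, and it is free of cryogenic organolithium chemistry. The chosen plan sets against it a bought benzene ring, a robust carbinol precursor 5 in place of a labile carbene, and a silyl ether already in place after the key step.

**Alternative 2: one-carbon ring expansion of a benzofuranone.**
- Cut: C4a-C4 and C4-C3, with C4 as the inserted carbon.
- Forward: trimethylsilyldiazomethane with Sc(OTf)3 adds to the ketone of benzofuranone A4, the aryl carbon migrates with loss of N2, and chroman-3-one A3 results, with the full side chain already in place.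
- Merits: the chain is complete before the ring step, so little remains afterwards. The conditions are mild Lewis-acid catalysis without organolithium reagents. The C8 methyl and C6 oxygen come with a simple arene.
- Weak points: the quaternary alpha-aryloxy ketone stereocentre of A4 has no chiral-pool source and must be made enantioselectively. Migration of the quaternary C2 competes with aryl migration and would give the isomeric chroman-4-one. A3 still needs reduction and dehydration to reach C3=C4, an acid-promoted elimination next to the ionisable C2-O1 bond. The enolisable benzylic ketone of A3 is itself sensitive.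
- Comparison: in its late stage this road is better than the chosen plan, whose chain extension after ring closure is linear and long. The chosen plan answers with a stereocentre that costs nothing and a ring closure that gives the chromene oxidation level directly.

**Alternative 3: desymmetrising ring-closing metathesis.**
- Cut: C3=C4.
- Forward: the chiral alkylidene Mo(N-2,6-i-Pr2C6H3)(CHCMe2Ph)(3,3'-di-tert-butyl-5,5',6,6'-tetramethylbiphenyl-2,2'-diolate) joins the styrene carbon of triene A6 to one of its two enantiotopic vinyl groups and releases ethylene, giving vinylchromene A5.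
- Merits: the stereocentre is set by a catalyst, either enantiomer is available, and the optical purity does not depend on a natural terpene. In this respect it is better than the chosen plan, whose enantiomeric purity is capped by that of commercial 3.
- Weak points: A6 is the aryl ether of a tertiary bis-allylic alcohol with a 2,6-disubstituted phenol. No simple substitution makes this bond, and the ether is prone to ionise. The catalyst is highly air-sensitive. A5 carries only two of the sixteen chain carbons, so fourteen carbons and both stereodefined trisubstituted olefins remain to be built from a vinyl group in the presence of the chromene olefin.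
- Comparison: the chosen plan has no stereo-determining step at all. It starts with six chain carbons and the E olefin in place, and builds one olefin, not two.

Key step: step 4

Assumption: (R)-(−)-linalool 3 is taken as commercially available in high enantiomeric purity; since no step breaks a bond to its carbinol carbon, the enantiomeric purity of 21 is that of 3. Mesityllithium is prepared in a separate flask from 2-bromomesitylene and t-BuLi and transferred by cannula.

## Route

Step 1
Reactants: 1 3-bromo-4-fluorophenol
Product: 2 (3-bromo-4-fluorophenoxy)triisopropylsilane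
Conditions: i-Pr3SiCl, imidazole, DMF, rt
Reagents that add atoms: triisopropylsilyl chloride, CC(C)[Si](Cl)(C(C)C)C(C)C
Why: Silylation of a phenol with a silyl chloride and imidazole; the triisopropylsilyl ether withstands organolithium bases and shields the ring positions beside its oxygen from lithiation in step 4.

Step 2
Reactants: 2 (3-bromo-4-fluorophenoxy)triisopropylsilane; 3 (R)-linalool, (3R)-3,7-dimethylocta-1,6-dien-3-ol
Product: 4 (1E,3R)-1-[2-fluoro-5-(triisopropylsilyloxy)phenyl]-3,7-dimethylocta-1,6-dien-3-ol
Conditions: Pd(OAc)2 (5 mol%), P(o-tol)3 (10 mol%), Et3N, MeCN, 90 °C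
Reagents that add atoms: none
Why: Heck reaction: zerovalent palladium formed in situ inserts into C-Br, the aryl group adds to the terminal carbon of the vinyl group, and beta-hydride elimination can only take the benzylic hydrogen because the carbinol carbon has none, which gives the E styrene. The trisubstituted olefin is too hindered to insert and the stereocentre is not touched.

Step 3
Reactants: 4 (1E,3R)-1-[2-fluoro-5-(triisopropylsilyloxy)phenyl]-3,7-dimethylocta-1,6-dien-3-ol
Product: 5 (1Z,3R)-1-[2-fluoro-5-(triisopropylsilyloxy)phenyl]-3,7-dimethylocta-1,6-dien-3-ol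
Conditions: fac-Ir(ppy)3 (1 mol%), blue LEDs (450 nm), degassed MeCN, rt
Reagents that add atoms: none
Why: Contra-thermodynamic E to Z isomerisation of a styrene by triplet energy transfer from the excited iridium complex; the Z isomer is twisted out of conjugation by the clash between the tertiary carbinol and the ortho positions, accepts energy poorly and accumulates. It is run before ring closure, when no photolabile chromene is present.

Step 4
Reactants: 5 (1Z,3R)-1-[2-fluoro-5-(triisopropylsilyloxy)phenyl]-3,7-dimethylocta-1,6-dien-3-ol; 6 iodomethane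
Product: 10 (2R)-2,8-dimethyl-2-(4-methylpent-3-en-1-yl)-6-(triisopropylsilyloxy)-2H-chromene, via dilithiated aryl fluoride 7 (not isolated), via aryne lithium alkoxide 8 (not isolated), via 8-lithiochromene 9 (not isolated)
Conditions: n-BuLi (1.0 equiv), THF, −78 °C; mesityllithium (1.2 equiv), −78 → −20 °C; MeI (3 equiv), −78 °C → rt
Reagents that add atoms: none
Why: n-BuLi makes the lithium alkoxide, mesityllithium removes the ring proton ortho to fluorine (the future C8) to give 7, and on warming 7 loses LiF to the C8-C8a aryne 8. The alkoxide, held beside C8a by the Z olefin, adds in the plane of the ring to C8a (6-exo-dig with respect to the aryne bond), closing the pyran ring and leaving the carbanion on C8 as aryllithium 9, which iodomethane alkylates at carbon. The closest known reaction type is the base-induced aryne ring closure of a haloarene carrying a heteroatom nucleophile on an ortho side chain, with electrophilic capture of the aryllithium so formed; aryllithium bases are established for deprotonation ortho to fluorine. No stereocentre is formed and no bond to C2 is broken, so the R configuration of linalool is retained. Site selectivity of lithiation rests on fluorine being the strongest acidifying group on the ring, on the bulky silyl group blocking the positions beside the C6 oxygen, and on C4a being substituted, so that only the C8-C8a aryne can form. Oxygen can add only at C8a because the three-atom cis tether does not reach C8. Mesityllithium does not add to the styrene and ends as inert mesitylene, so no proton source is left to destroy 9 before the methyl quench.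

Step 5
Reactants: 10 (2R)-2,8-dimethyl-2-(4-methylpent-3-en-1-yl)-6-(triisopropylsilyloxy)-2H-chromene
Product: 11 (2E)-5-[(2R)-2,8-dimethyl-6-(triisopropylsilyloxy)-2H-chromen-2-yl]-2-methylpent-2-en-1-ol
Conditions: SeO2 (0.3 equiv), t-BuOOH (3 equiv), salicylic acid (0.1 equiv), CH2Cl2, rt
Reagents that add atoms: tert-butyl hydroperoxide, CC(C)(C)OO; selenium dioxide, O=[Se]=O
Why: Allylic oxidation with catalytic SeO2 (ene reaction, then [2,3]-sigmatropic shift) converts isopropylidene termini into (E)-2-methylalk-2-en-1-ols. The chromene olefin has no allylic hydrogen because C2 is quaternary, so only the chain terminus reacts.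

Step 6
Reactants: 11 (2E)-5-[(2R)-2,8-dimethyl-6-(triisopropylsilyloxy)-2H-chromen-2-yl]-2-methylpent-2-en-1-ol
Product: 12 (2R)-2-[(3E)-5-bromo-4-methylpent-3-en-1-yl]-2,8-dimethyl-6-(triisopropylsilyloxy)-2H-chromene
Conditions: CBr4, PPh3, CH2Cl2, 0 °C
Reagents that add atoms: carbon tetrabromide, BrC(Br)(Br)Br
Why: Appel reaction: bromide displaces the oxyphosphonium group at the primary allylic carbon under neutral conditions, without allylic transposition or change of olefin geometry, and without acid that could ionise C2-O1.

Step 7
Reactants: 12 (2R)-2-[(3E)-5-bromo-4-methylpent-3-en-1-yl]-2,8-dimethyl-6-(triisopropylsilyloxy)-2H-chromene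
Product: 13 (4E)-7-[(2R)-2,8-dimethyl-6-(triisopropylsilyloxy)-2H-chromen-2-yl]-4-methylhept-4-enenitrile
Conditions: MeCN (5 equiv), n-BuLi (4.5 equiv), THF, −78 °C; then 12, −78 → −40 °C
Reagents that add atoms: acetonitrile, CC#N
Why: SN2 alkylation of lithioacetonitrile by a primary allylic bromide, a standard two-carbon homologation of terpenoid allylic halides; the excess of nucleophile suppresses double alkylation.

Step 8
Reactants: 13 (4E)-7-[(2R)-2,8-dimethyl-6-(triisopropylsilyloxy)-2H-chromen-2-yl]-4-methylhept-4-enenitrile
Product: 15 (4E)-7-[(2R)-2,8-dimethyl-6-(triisopropylsilyloxy)-2H-chromen-2-yl]-4-methylhept-4-enal, via N-diisobutylalumanyl aldimine 14 (not isolated)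
Conditions: i-Bu2AlH (1.3 equiv), CH2Cl2, −78 °C; aq. tartaric acid, 0 °C → rt
Reagents that add atoms: water, O
Why: Partial reduction of a nitrile with i-Bu2AlH stops at the N-aluminated aldimine 14, which is hydrolysed to the aldehyde on mildly acidic work-up; the aryl silyl ether, the chromene and the olefins are inert.

Step 9
Reactants: 16 methyl 2-[bis(2,2,2-trifluoroethoxy)phosphoryl]acetate; 17 5-bromo-2-methylpent-2-ene
Product: 18 methyl 2-[bis(2,2,2-trifluoroethoxy)phosphoryl]-6-methylhept-5-enoate (racemic)
Conditions: NaH, DMF, 0 °C; then 17, 50 °C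
Reagents that add atoms: none
Why: C-alkylation of the sodium enolate of a phosphonoacetate with a primary bromide; a second alkylation is slow for steric reasons. The new stereocentre is racemic and disappears in step 10.

Step 10
Reactants: 15 (4E)-7-[(2R)-2,8-dimethyl-6-(triisopropylsilyloxy)-2H-chromen-2-yl]-4-methylhept-4-enal; 18 methyl 2-[bis(2,2,2-trifluoroethoxy)phosphoryl]-6-methylhept-5-enoate
Product: 19 methyl (2Z,6E)-9-[(2R)-2,8-dimethyl-6-(triisopropylsilyloxy)-2H-chromen-2-yl]-6-methyl-2-(4-methylpent-3-en-1-yl)nona-2,6-dienoate
Conditions: 18 (1.3 equiv), KN(SiMe3)2, 18-crown-6, THF, −78 °C; then 15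
Reagents that add atoms: none
Why: Still-Gennari variant of the Horner-Wadsworth-Emmons reaction: with electron-poor trifluoroethyl phosphonate esters and a dissociated potassium counter-ion, elimination from the kinetic adduct outruns equilibration, which places the ester cis to the new chain (2Z). The preformed phosphonate anion is not basic enough to enolise the aldehyde at −78 °C.

Step 11
Reactants: 19 methyl (2Z,6E)-9-[(2R)-2,8-dimethyl-6-(triisopropylsilyloxy)-2H-chromen-2-yl]-6-methyl-2-(4-methylpent-3-en-1-yl)nona-2,6-dienoate
Product: 20 methyl (2Z,6E)-9-[(2R)-6-hydroxy-2,8-dimethyl-2H-chromen-2-yl]-6-methyl-2-(4-methylpent-3-en-1-yl)nona-2,6-dienoate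
Conditions: Bu4NF (1.2 equiv), AcOH (1.2 equiv), THF, 0 °C → rt
Reagents that add atoms: none
Why: Fluoride cleavage of an aryl silyl ether, driven by the strength of the Si-F bond; acetic acid protonates the phenoxide at once, so the electron-rich chromenol is not left as its air-sensitive anion and the ester is untouched.

Step 12
Reactants: 20 methyl (2Z,6E)-9-[(2R)-6-hydroxy-2,8-dimethyl-2H-chromen-2-yl]-6-methyl-2-(4-methylpent-3-en-1-yl)nona-2,6-dienoate
Product: 21 (R)-sargachromenol, (2Z,6E)-9-[(2R)-6-hydroxy-2,8-dimethyl-2H-chromen-2-yl]-6-methyl-2-(4-methylpent-3-en-1-yl)nona-2,6-dienoic acid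
Conditions: LiOH·H2O (5 equiv), degassed THF/MeOH/H2O, Ar, rt → 40 °C; then 1 M HCl to pH 3
Reagents that add atoms: lithium hydroxide, [Li+].[OH-]
Why: Saponification of the methyl ester by acyl substitution with hydroxide, followed by acidification. Oxygen is excluded because the phenoxide is present, and the temperature is kept low to guard the 2Z geometry.

## Compound list

1 | 3-bromo-4-fluorophenol | Oc1ccc(F)c(Br)c1 | starting material
2 | (3-bromo-4-fluorophenoxy)triisopropylsilane | CC(C)[Si](Oc1ccc(F)c(Br)c1)(C(C)C)C(C)C | intermediate
3 | (R)-linalool, (3R)-3,7-dimethylocta-1,6-dien-3-ol | C=C[C@](C)(O)CCC=C(C)C | starting material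
4 | (1E,3R)-1-[2-fluoro-5-(triisopropylsilyloxy)phenyl]-3,7-dimethylocta-1,6-dien-3-ol | CC(C)=CCC[C@@](C)(O)/C=C/c1cc(O[Si](C(C)C)(C(C)C)C(C)C)ccc1F | intermediate
5 | (1Z,3R)-1-[2-fluoro-5-(triisopropylsilyloxy)phenyl]-3,7-dimethylocta-1,6-dien-3-ol | CC(C)=CCC[C@@](C)(O)/C=C\c1cc(O[Si](C(C)C)(C(C)C)C(C)C)ccc1F | intermediate
6 | iodomethane | CI | starting material
7 | lithium (1Z,3R)-1-[2-fluoro-3-lithio-5-(triisopropylsilyloxy)phenyl]-3,7-dimethylocta-1,6-dien-3-olate | CC(C)=CCC[C@@](C)(O[Li])/C=C\c1cc(O[Si](C(C)C)(C(C)C)C(C)C)cc([Li])c1F | intermediate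
8 | lithium (1Z,3R)-1-[2,3-didehydro-5-(triisopropylsilyloxy)phenyl]-3,7-dimethylocta-1,6-dien-3-olate (C8-C8a aryne) | CC(C)=CCC[C@@](C)(O[Li])/C=C\C1=CC(O[Si](C(C)C)(C(C)C)C(C)C)=CC#C1 | intermediate
9 | [(2R)-2-methyl-2-(4-methylpent-3-en-1-yl)-6-(triisopropylsilyloxy)-2H-chromen-8-yl]lithium | CC(C)=CCC[C@]1(C)C=Cc2cc(O[Si](C(C)C)(C(C)C)C(C)C)cc([Li])c2O1 | intermediate
10 | (2R)-2,8-dimethyl-2-(4-methylpent-3-en-1-yl)-6-(triisopropylsilyloxy)-2H-chromene | CC(C)=CCC[C@]1(C)C=Cc2cc(O[Si](C(C)C)(C(C)C)C(C)C)cc(C)c2O1 | intermediate
11 | (2E)-5-[(2R)-2,8-dimethyl-6-(triisopropylsilyloxy)-2H-chromen-2-yl]-2-methylpent-2-en-1-ol | OC/C(C)=C/CC[C@]1(C)C=Cc2cc(O[Si](C(C)C)(C(C)C)C(C)C)cc(C)c2O1 | intermediate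
12 | (2R)-2-[(3E)-5-bromo-4-methylpent-3-en-1-yl]-2,8-dimethyl-6-(triisopropylsilyloxy)-2H-chromene | BrC/C(C)=C/CC[C@]1(C)C=Cc2cc(O[Si](C(C)C)(C(C)C)C(C)C)cc(C)c2O1 | intermediate
13 | (4E)-7-[(2R)-2,8-dimethyl-6-(triisopropylsilyloxy)-2H-chromen-2-yl]-4-methylhept-4-enenitrile | N#CCC/C(C)=C/CC[C@]1(C)C=Cc2cc(O[Si](C(C)C)(C(C)C)C(C)C)cc(C)c2O1 | intermediate
14 | (4E)-N-[bis(2-methylpropyl)alumanyl]-7-[(2R)-2,8-dimethyl-6-(triisopropylsilyloxy)-2H-chromen-2-yl]-4-methylhept-4-en-1-imine | CC(C)C[Al](CC(C)C)N=CCC/C(C)=C/CC[C@]1(C)C=Cc2cc(O[Si](C(C)C)(C(C)C)C(C)C)cc(C)c2O1 | intermediate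
15 | (4E)-7-[(2R)-2,8-dimethyl-6-(triisopropylsilyloxy)-2H-chromen-2-yl]-4-methylhept-4-enal | O=CCC/C(C)=C/CC[C@]1(C)C=Cc2cc(O[Si](C(C)C)(C(C)C)C(C)C)cc(C)c2O1 | intermediate
16 | methyl 2-[bis(2,2,2-trifluoroethoxy)phosphoryl]acetate | COC(=O)CP(=O)(OCC(F)(F)F)OCC(F)(F)F | starting material
17 | 5-bromo-2-methylpent-2-ene | CC(C)=CCCBr | starting material
18 | methyl 2-[bis(2,2,2-trifluoroethoxy)phosphoryl]-6-methylhept-5-enoate (racemic) | COC(=O)C(CCC=C(C)C)P(=O)(OCC(F)(F)F)OCC(F)(F)F | intermediate
19 | methyl (2Z,6E)-9-[(2R)-2,8-dimethyl-6-(triisopropylsilyloxy)-2H-chromen-2-yl]-6-methyl-2-(4-methylpent-3-en-1-yl)nona-2,6-dienoate | CC(C)=CCC/C(=C/CC/C(C)=C/CC[C@]1(C)C=Cc2cc(O[Si](C(C)C)(C(C)C)C(C)C)cc(C)c2O1)C(=O)OC | intermediate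
20 | methyl (2Z,6E)-9-[(2R)-6-hydroxy-2,8-dimethyl-2H-chromen-2-yl]-6-methyl-2-(4-methylpent-3-en-1-yl)nona-2,6-dienoate | CC(C)=CCC/C(=C/CC/C(C)=C/CC[C@]1(C)C=Cc2cc(O)cc(C)c2O1)C(=O)OC | intermediate
21 | (R)-sargachromenol, (2Z,6E)-9-[(2R)-6-hydroxy-2,8-dimethyl-2H-chromen-2-yl]-6-methyl-2-(4-methylpent-3-en-1-yl)nona-2,6-dienoic acid | CC(C)=CCC/C(=C/CC/C(C)=C/CC[C@]1(C)C=Cc2cc(O)cc(C)c2O1)C(=O)O | target

## Step count and risk

Total step count: 12. Longest linear sequence: 11 steps (steps 1 to 8 and 10 to 12, from 1); step 9 is a one-step side branch.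

**Step 4 (key step).** Two processes threaten it. If lithiation at C8 is incomplete when LiF loss begins, remaining mesityllithium or aryllithium adds to the aryne in competition with the alkoxide. And the C8 aryllithium 9 may be protonated by the medium at the temperature needed for aryne formation, before iodomethane is added. Alkoxide-directed lithiation at the ring position next to the side arm is a further, less likely, diversion. Fallback: ring closure and methylation are separated. Starting from 5, lithium 2,2,6,6-tetramethylpiperidide (3 equiv, THF, −78 → 0 °C) generates the aryne. This amide is too hindered to add to it, and the amine set free protonates C8 on purpose, giving (2R)-2-methyl-2-(4-methylpent-3-en-1-yl)-6-(triisopropylsilyloxy)-2H-chromene F1. Ortho-lithiation of F1 directed by O1 (n-BuLi, TMEDA, Et2O, 0 °C; the silyl group blocks C5 and C7), then iodomethane, returns to the route at 10. The same two bonds form, in two operations.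

**Step 3.** The photostationary mixture may stop short of high Z content, because the ortho-fluoro styrene is a weak energy acceptor in both geometries. Residual E isomer cannot cyclise in step 4 and would be consumed there by intermolecular aryne reactions. Fallback: the cis olefin is made by semi-hydrogenation. Starting from 2, Sonogashira coupling (PdCl2(PPh3)2, CuI, Et3N, 60 °C) with (3R)-3,7-dimethyloct-6-en-1-yn-3-ol F2 gives (3R)-1-[2-fluoro-5-(triisopropylsilyloxy)phenyl]-3,7-dimethyloct-6-en-1-yn-3-ol F3. F2 is obtained from the commercial racemate by preparative chromatography on a chiral stationary phase. Hydrogenation of F3 over Pd/CaCO3 poisoned with Pb(OAc)2 and quinoline returns to the route at 5.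

**Step 5.** Conversion may stall, the alcohol may be over-oxidised to the enal, or the peroxide may attack the electron-rich chromene. Fallback: the terminus is functionalised by cross-metathesis. Starting from 10, methacrolein and the second-generation Hoveyda-Grubbs catalyst RuCl2(H2IMes)(=CH-C6H4-2-O-i-Pr) in CH2Cl2 at 40 °C exchange the isopropylidene end, with loss of isobutene. The product is (2E)-5-[(2R)-2,8-dimethyl-6-(triisopropylsilyloxy)-2H-chromen-2-yl]-2-methylpent-2-enal F4; the ring olefin is endocyclic and inert. Reduction with NaBH4 and CeCl3·7H2O in MeOH at 0 °C returns to the route at 11. Any enal formed by over-oxidation in step 5 is this same compound and is recovered the same way.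

**Step 10.** The alpha-branch of phosphonate 18 may slow the addition and erode Z selectivity, giving an ester mixture that is hard to separate. Fallback: geometry is set at the disubstituted stage and the branch is added afterwards.
- Phosphonate 16 is brominated at carbon (NaH, then N-bromosuccinimide) to methyl 2-[bis(2,2,2-trifluoroethoxy)phosphoryl]-2-bromoacetate F5.
- Olefination of 15 with F5 (KN(SiMe3)2, 18-crown-6, THF, −78 °C) gives methyl (2E,6E)-2-bromo-9-[(2R)-2,8-dimethyl-6-(triisopropylsilyloxy)-2H-chromen-2-yl]-6-methylnona-2,6-dienoate F6, with the ester cis to the chain.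
- Negishi coupling of F6 with (4-methylpent-3-en-1-yl)zinc bromide F7, made from 17 and zinc, under Pd(P(t-Bu)3)2 in THF at rt replaces bromine with retention of geometry and returns to the route at 19.

**Step 12.** Hydrolysis of the hindered ester is slow. Over that time the 2Z enoate may isomerise to E under base, and the phenoxide may be oxidised by traces of air. Fallback: the acid is reached by adjusting the oxidation state, not by hydrolysis, with the phenol still protected. Starting from 19:
- i-Bu2AlH (CH2Cl2, −78 °C) gives (2Z,6E)-9-[(2R)-2,8-dimethyl-6-(triisopropylsilyloxy)-2H-chromen-2-yl]-6-methyl-2-(4-methylpent-3-en-1-yl)nona-2,6-dien-1-ol F8.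
- MnO2 (CH2Cl2, rt) gives (2Z,6E)-9-[(2R)-2,8-dimethyl-6-(triisopropylsilyloxy)-2H-chromen-2-yl]-6-methyl-2-(4-methylpent-3-en-1-yl)nona-2,6-dienal F9, which is used at once.
- Pinnick oxidation (NaClO2, NaH2PO4, 2-methylbut-2-ene, t-BuOH/H2O) gives (2Z,6E)-9-[(2R)-2,8-dimethyl-6-(triisopropylsilyloxy)-2H-chromen-2-yl]-6-methyl-2-(4-methylpent-3-en-1-yl)nona-2,6-dienoic acid F10.
- Bu4NF with AcOH in THF removes the silyl group and returns to the route at 21.

## Further compounds

F1 | step 4 | (2R)-2-methyl-2-(4-methylpent-3-en-1-yl)-6-(triisopropylsilyloxy)-2H-chromene | CC(C)=CCC[C@]1(C)C=Cc2cc(O[Si](C(C)C)(C(C)C)C(C)C)ccc2O1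
F2 | step 3 | (3R)-3,7-dimethyloct-6-en-1-yn-3-ol | C#C[C@](C)(O)CCC=C(C)C
F3 | step 3 | (3R)-1-[2-fluoro-5-(triisopropylsilyloxy)phenyl]-3,7-dimethyloct-6-en-1-yn-3-ol | CC(C)=CCC[C@@](C)(O)C#Cc1cc(O[Si](C(C)C)(C(C)C)C(C)C)ccc1F
F4 | step 5 | (2E)-5-[(2R)-2,8-dimethyl-6-(triisopropylsilyloxy)-2H-chromen-2-yl]-2-methylpent-2-enal | O=C/C(C)=C/CC[C@]1(C)C=Cc2cc(O[Si](C(C)C)(C(C)C)C(C)C)cc(C)c2O1
F5 | step 10 | methyl 2-[bis(2,2,2-trifluoroethoxy)phosphoryl]-2-bromoacetate | COC(=O)C(Br)P(=O)(OCC(F)(F)F)OCC(F)(F)F
F6 | step 10 | methyl (2E,6E)-2-bromo-9-[(2R)-2,8-dimethyl-6-(triisopropylsilyloxy)-2H-chromen-2-yl]-6-methylnona-2,6-dienoate | Br/C(=C/CC/C(C)=C/CC[C@]1(C)C=Cc2cc(O[Si](C(C)C)(C(C)C)C(C)C)cc(C)c2O1)C(=O)OC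
F7 | step 10 | (4-methylpent-3-en-1-yl)zinc bromide | CC(C)=CCC[Zn]Br
F8 | step 12 | (2Z,6E)-9-[(2R)-2,8-dimethyl-6-(triisopropylsilyloxy)-2H-chromen-2-yl]-6-methyl-2-(4-methylpent-3-en-1-yl)nona-2,6-dien-1-ol | CC(C)=CCC/C(=C/CC/C(C)=C/CC[C@]1(C)C=Cc2cc(O[Si](C(C)C)(C(C)C)C(C)C)cc(C)c2O1)CO
F9 | step 12 | (2Z,6E)-9-[(2R)-2,8-dimethyl-6-(triisopropylsilyloxy)-2H-chromen-2-yl]-6-methyl-2-(4-methylpent-3-en-1-yl)nona-2,6-dienal | CC(C)=CCC/C(=C/CC/C(C)=C/CC[C@]1(C)C=Cc2cc(O[Si](C(C)C)(C(C)C)C(C)C)cc(C)c2O1)C=O
F10 | step 12 | (2Z,6E)-9-[(2R)-2,8-dimethyl-6-(triisopropylsilyloxy)-2H-chromen-2-yl]-6-methyl-2-(4-methylpent-3-en-1-yl)nona-2,6-dienoic acid | CC(C)=CCC/C(=C/CC/C(C)=C/CC[C@]1(C)C=Cc2cc(O[Si](C(C)C)(C(C)C)C(C)C)cc(C)c2O1)C(=O)O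
A1 | alternative 1 | (2R)-2,8-dimethyl-2-(4-methylpent-3-en-1-yl)-2H-chromen-6-ol | CC(C)=CCC[C@]1(C)C=Cc2cc(O)cc(C)c2O1
A2 | alternative 1 | pentacarbonyl{{[(3Z,5R)-5,9-dimethyldeca-3,8-dien-1-yn-5-yl]oxy}(prop-1-en-2-yl)methylidene}chromium | CC(C)=CCC[C@@](C)(OC(C(C)=C)=[Cr](=C=O)(=C=O)(=C=O)(=C=O)=C=O)/C=C\C#C
A3 | alternative 2 | methyl (2Z,6E)-9-[(2R)-2,8-dimethyl-3-oxo-6-(pivaloyloxy)chroman-2-yl]-6-methyl-2-(4-methylpent-3-en-1-yl)nona-2,6-dienoate | CC(C)=CCC/C(=C/CC/C(C)=C/CC[C@]1(C)C(=O)Cc2cc(OC(=O)C(C)(C)C)cc(C)c2O1)C(=O)OC
A4 | alternative 2 | methyl (2Z,6E)-9-[(2R)-2,7-dimethyl-3-oxo-5-(pivaloyloxy)-2,3-dihydro-1-benzofuran-2-yl]-6-methyl-2-(4-methylpent-3-en-1-yl)nona-2,6-dienoate | CC(C)=CCC/C(=C/CC/C(C)=C/CC[C@]1(C)C(=O)c2cc(OC(=O)C(C)(C)C)cc(C)c2O1)C(=O)OC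
A5 | alternative 3 | (R)-tert-butyl[(2-ethenyl-2,8-dimethyl-2H-chromen-6-yl)oxy]dimethylsilane | C=C[C@]1(C)C=Cc2cc(O[Si](C)(C)C(C)(C)C)cc(C)c2O1
A6 | alternative 3 | tert-butyl{3-ethenyl-5-methyl-4-[(3-methylpenta-1,4-dien-3-yl)oxy]phenoxy}dimethylsilane | C=CC(C)(C=C)Oc1c(C)cc(O[Si](C)(C)C(C)(C)C)cc1C=C
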